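## Retrosynthetic overview

1. Target 9 ⇐ tri-O-methyl ether 8 by a final global O-demethylation.
2. 8 ⇐ stilbene 4 + aryl(mesityl)iodonium salt 7. One Cu-catalysed enantioselective anti-oxyarylation forms the C3–aryl bond and the O1–C2 bond, and with them the dihydrofuran ring (the only ring made; the three benzene rings are bought) and both stereocentres.
3. Enabling feature: C3a is flanked by two oxygens (O1 on C7a, OH on C4), so the ring-opened precursor is a C2v-symmetric 2,6-dihydroxyaryl stilbene in which either hydroxyl closes the ring. The C6 formyl group (para to C3a) and the para oxygen of the C2 aryl make C2 the cation-stabilised and C3 the aryl-accepting alkene carbon. The resorcinol ring is joined through its carbon meta to both oxygens, which is not a nucleophilic position, so it is used as an iodine(III)/Cu(III) electrophile.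
4. 4 ⇐ bromide 2 + alkenylboronic acid 3 (Suzuki–Miyaura); 2 ⇐ 1; 7 ⇐ 5 + mesitylene.

Key step: step 4

Assumption: the sense of induction of the Cu–bis(oxazoline) catalyst on this new substrate class cannot be derived from precedent; the two ligand enantiomers are equally available, and the one that furnishes the (2S,3S) product is used.

## Route

Step 1
Reactants: 1 4-bromo-3,5-dimethoxybenzaldehyde
Product: 2 4-bromo-3,5-dihydroxybenzaldehyde
Conditions: BBr3 (3.5 equiv), CH2Cl2, −78 °C → rt; then H2O
Reagents that add atoms: none
Why: BBr3 cleavage of aryl methyl ethers (Lewis acid–base adduct, then bromide attack at methyl) should free both phenols, since the aldehyde and the aryl bromide are inert to it and no stereocentre is present.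

Step 2
Reactants: 2 4-bromo-3,5-dihydroxybenzaldehyde; 3 (E)-[2-(4-methoxyphenyl)ethenyl]boronic acid
Product: 4 (E)-3,5-dihydroxy-4-[2-(4-methoxyphenyl)ethenyl]benzaldehyde
Conditions: Pd(OAc)2 (3 mol %), SPhos (6 mol %), K3PO4 (4 equiv), 1,4-dioxane/H2O 4:1 (degassed), 80 °C; acidify to pH 4 on work-up
Reagents that add atoms: none
Why: Suzuki–Miyaura coupling with retention of the E geometry of 3 should give the stilbene, because the biarylphosphine ligand copes with the di-ortho-substituted bromide, the para formyl group speeds oxidative addition and free phenols are tolerated as phenoxides.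

Step 3
Reactants: 5 1-iodo-3,5-dimethoxybenzene
Product: 7 (3,5-dimethoxyphenyl)(2,4,6-trimethylphenyl)iodonium trifluoromethanesulfonate, via aryl-λ3-iodane diacetate 6 (not isolated)
Conditions: mCPBA (1.1 equiv), AcOH, CH2Cl2, rt; then mesitylene (1.2 equiv), TfOH (1.1 equiv), 0 °C → rt; precipitation from Et2O
Reagents that add atoms: mesitylene Cc1cc(C)cc(C)c1; trifluoromethanesulfonic acid OS(=O)(=O)C(F)(F)F; acetic acid CC(=O)O (its atoms stay in 6 only)
Why: Peracid oxidation of the aryl iodide to the aryl-λ3-iodane followed by acid-promoted electrophilic substitution of mesitylene at iodine(III) (one-pot diaryliodonium synthesis) should give 7, and oxidising all of 5 before the strong acid is added keeps the electron-rich dimethoxyarene, deactivated once it carries iodine(III), from acting as the arene partner.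

Step 4
Reactants: 4 (E)-3,5-dihydroxy-4-[2-(4-methoxyphenyl)ethenyl]benzaldehyde; 7 (3,5-dimethoxyphenyl)(2,4,6-trimethylphenyl)iodonium trifluoromethanesulfonate
Product: 8 (2S,3S)-3-(3,5-dimethoxyphenyl)-4-hydroxy-2-(4-methoxyphenyl)-2,3-dihydro-1-benzofuran-6-carbaldehyde (2,3-trans)
Conditions: (CuOTf)2·PhMe (5 mol %), Ph-BOX (12 mol %, enantiomer chosen for (2S,3S)-8), 7 (1.2 equiv), 2,6-di-tert-butylpyridine (1.3 equiv), 4 Å MS, CH2Cl2, 0 → 25 °C
Reagents that add atoms: none
Why: Proposed new method: the chiral Cu(I)–bis(oxazoline) complex should add oxidatively to 7 to give an electrophilic aryl–Cu(III) species (the unhindered 3,5-dimethoxyphenyl is transferred, mesityl stays on iodine) that binds one face of the stilbene double bond, whereupon the hydroxyl lying on the opposite face attacks the anisyl-bearing carbon (future C2) and C–C reductive elimination from the resulting C3–Cu(III) alkyl places the aryl on C3 with retention, a net anti-oxyarylation. The closest known reaction type is the copper–bis(oxazoline)-catalysed enantioselective anti-oxyarylation of allylic amides with diaryliodonium salts (6-endo closure through the amide oxygen) and the related arylation-triggered semipinacol shift; here a phenol is the internal nucleophile and the ring is five-membered. The dihydrofuran ring closes in a 5-endo-trig mode onto the metal-activated, cation-like alkene, the mode known from halonium- and iodine(III)-induced cyclisations of 2-hydroxystilbenes. Both stereocentres arise in this one event: the ligand selects the alkene face that receives the aryl (C3), and anti addition across the E double bond fixes C2 relative to it as the 2,3-trans ring, while any cis isomer from a stepwise cationic path would converge on trans by reversible ionisation at C2 in step 5 without touching C3. Regioselectivity (aryl to C3, oxygen to C2) should be secured by the tether, which can only close a five-membered ring at C2, by the coplanar anisyl ring stabilising positive charge at C2, and by the formyl group para to C3a together with the twist of the di-ortho-substituted ring, which weaken stabilisation at C3; the two hydroxyls are equivalent, so no O-regioisomer exists. Chemoselectivity for C- over O-arylation is sought by keeping the phenols un-ionised (hindered pyridine base only, which also traps the triflic acid that would otherwise hydroalkoxylate the stilbene) and by the formyl-deactivated resorcinol ring.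

Step 5
Reactants: 8 (2S,3S)-3-(3,5-dimethoxyphenyl)-4-hydroxy-2-(4-methoxyphenyl)-2,3-dihydro-1-benzofuran-6-carbaldehyde
Product: 9 (2S,3S)-3-(3,5-dihydroxyphenyl)-4-hydroxy-2-(4-hydroxyphenyl)-2,3-dihydro-1-benzofuran-6-carbaldehyde
Conditions: BBr3 (8 equiv), CH2Cl2 (dilute), −78 → 0 °C; then ice-water
Reagents that add atoms: none
Why: BBr3 demethylation should cleave the three aryl methyl ethers, and since C3 carries no ionisable group and any reversible opening of the benzylic C2–O1 bond re-closes to the more stable 2,3-trans ring, neither stereocentre should be scrambled.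

## Compound list

1 | 4-bromo-3,5-dimethoxybenzaldehyde | COc1cc(C=O)cc(OC)c1Br | starting material
2 | 4-bromo-3,5-dihydroxybenzaldehyde | O=Cc1cc(O)c(Br)c(O)c1 | intermediate
3 | (E)-[2-(4-methoxyphenyl)ethenyl]boronic acid | COc1ccc(/C=C/B(O)O)cc1 | starting material
4 | (E)-3,5-dihydroxy-4-[2-(4-methoxyphenyl)ethenyl]benzaldehyde | COc1ccc(/C=C/c2c(O)cc(C=O)cc2O)cc1 | intermediate
5 | 1-iodo-3,5-dimethoxybenzene | COc1cc(I)cc(OC)c1 | starting material
6 | 1-[bis(acetyloxy)-λ3-iodanyl]-3,5-dimethoxybenzene | COc1cc(cc(OC)c1)I(OC(C)=O)OC(C)=O | intermediate (not isolated)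
7 | (3,5-dimethoxyphenyl)(2,4,6-trimethylphenyl)iodonium trifluoromethanesulfonate | COc1cc(cc(OC)c1)[I+]c1c(C)cc(C)cc1C.[O-]S(=O)(=O)C(F)(F)F | intermediate
8 | (2S,3S)-3-(3,5-dimethoxyphenyl)-4-hydroxy-2-(4-methoxyphenyl)-2,3-dihydro-1-benzofuran-6-carbaldehyde | O=Cc1cc(O)c2c(c1)O[C@H](c1ccc(OC)cc1)[C@H]2c1cc(OC)cc(OC)c1 | intermediate
9 | (2S,3S)-3-(3,5-dihydroxyphenyl)-4-hydroxy-2-(4-hydroxyphenyl)-2,3-dihydro-1-benzofuran-6-carbaldehyde | O=Cc1cc(O)c2c(c1)O[C@H](c1ccc(O)cc1)[C@H]2c1cc(O)cc(O)c1 | target

Total step count: 5
Longest linear sequence: 4 steps (1 → 2 → 4 → 8 → 9); the iodonium salt 7 is a one-step side branch.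

## Steps most likely to fail

**1. Step 4 (proposed new method).**
- What may go wrong: O-arylation of the un-ionised phenols, or of the product phenol, may outrun alkene arylation. Aryl transfer to the wrong alkene terminus, followed by proton loss, would give a triarylethene. The ligand may discriminate the two alkene faces poorly.
- Fallback (known chemistry, sets out from 2, returns at 8):
  - Acetalisation of 2 (ethylene glycol, TsOH, PhMe, Dean–Stark) should give 2-(4-bromo-3,5-dihydroxyphenyl)-1,3-dioxolane F1.
  - MOMCl/i-Pr2NEt should give 2-[4-bromo-3,5-bis(methoxymethoxy)phenyl]-1,3-dioxolane F2.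
  - Pd-catalysed ketone α-arylation of commercial 4′-methoxyacetophenone with F2 (Pd2(dba)3, XPhos, NaOtBu, PhMe, 80 °C) should give the deoxybenzoin 2-[4-(1,3-dioxolan-2-yl)-2,6-bis(methoxymethoxy)phenyl]-1-(4-methoxyphenyl)ethan-1-one F3.
  - A second α-arylation with commercial 1-bromo-3,5-dimethoxybenzene (Pd(OAc)2, P(t-Bu)3, NaOtBu) forms the same C3–aryl bond and should give the racemic, configurationally labile 2-(3,5-dimethoxyphenyl)-2-[4-(1,3-dioxolan-2-yl)-2,6-bis(methoxymethoxy)phenyl]-1-(4-methoxyphenyl)ethan-1-one F4.
  - Asymmetric transfer hydrogenation with dynamic kinetic resolution (RuCl(p-cymene)(TsDPEN), HCO2H/Et3N, catalyst enantiomer chosen to give the 2S methine) should set the diaryl-methine centre and give (2S)-2-(3,5-dimethoxyphenyl)-2-[4-(1,3-dioxolan-2-yl)-2,6-bis(methoxymethoxy)phenyl]-1-(4-methoxyphenyl)ethan-1-ol F5. Its carbinol configuration is of no consequence.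
  - HCl (cat., aq.) in MeOH at 45 °C with aqueous work-up should remove both MOM groups and the acetal and close the ring by SN1 cyclodehydration at the anisyl carbinol, trans to the C3 aryl, to give 8.

**2. Step 5.**
- What may go wrong: Lewis-acid ionisation of the benzylic C2–O1 bond may be followed by intermolecular trapping (oligomerisation) instead of re-closure. The BBr3-activated formyl group may undergo Friedel–Crafts attack by the electron-rich resorcinol rings.
- Fallback (sets out from 2, returns at 9, with base-labile protecting groups in place of the methyl ethers):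
  - Heck coupling of 2 with commercial 4-(tert-butyldimethylsilyloxy)styrene (Pd2(dba)3, P(t-Bu)3, Cy2NMe, dioxane, 70 °C) should give (E)-4-{2-[4-(tert-butyldimethylsilyloxy)phenyl]ethenyl}-3,5-dihydroxybenzaldehyde F6.
  - Commercial 5-iodoresorcinol is acetylated (Ac2O, pyridine) to 5-iodo-1,3-phenylene diacetate F7.
  - F7 is converted in one pot (mCPBA, TfOH, mesitylene, CH2Cl2, 0 °C → rt) into [3,5-bis(acetyloxy)phenyl](2,4,6-trimethylphenyl)iodonium trifluoromethanesulfonate F8. The acetoxy groups make this ring too electron-poor to compete with mesitylene.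
  - The step-4 oxyarylation applied to F6 and F8 should give (2S,3S)-3-[3,5-bis(acetyloxy)phenyl]-2-[4-(tert-butyldimethylsilyloxy)phenyl]-4-hydroxy-2,3-dihydro-1-benzofuran-6-carbaldehyde F9.
  - K2CO3 in MeOH (0 °C → rt, under argon) should cleave the two aryl acetates and the aryl silyl ether in one mild, non-acidic operation to give 9.

**3. Step 3.**
- What may go wrong: the electron-rich ring of not-yet-oxidised 5 may be attacked by the iodine(III) electrophile in place of mesitylene (self-arylation to oligomeric iodonium salts), or the ring may be oxidised by the peracid.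
- Fallback (sets out from 5, returns at 7):
  - Iodine–magnesium exchange (i-PrMgCl·LiCl, THF, −20 °C) and quenching with Bu3SnCl should give tributyl(3,5-dimethoxyphenyl)stannane F10.
  - Ipso-substitution of tin by the mesityl-λ3-iodane generated from commercial (diacetoxyiodo)mesitylene and TfOH (CH2Cl2, −40 → 0 °C) should give 7 regiospecifically. The iodine(III) is carried by the mesityl partner, so the dimethoxyarene is never exposed to an oxidant.

## Further compounds

F1 | step 4 | 2-(4-bromo-3,5-dihydroxyphenyl)-1,3-dioxolane | Oc1cc(C2OCCO2)cc(O)c1Br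
F2 | step 4 | 2-[4-bromo-3,5-bis(methoxymethoxy)phenyl]-1,3-dioxolane | COCOc1cc(C2OCCO2)cc(OCOC)c1Br
F3 | step 4 | 2-[4-(1,3-dioxolan-2-yl)-2,6-bis(methoxymethoxy)phenyl]-1-(4-methoxyphenyl)ethan-1-one | COCOc1cc(C2OCCO2)cc(OCOC)c1CC(=O)c1ccc(OC)cc1
F4 | step 4 | rac-2-(3,5-dimethoxyphenyl)-2-[4-(1,3-dioxolan-2-yl)-2,6-bis(methoxymethoxy)phenyl]-1-(4-methoxyphenyl)ethan-1-one | COCOc1cc(C2OCCO2)cc(OCOC)c1C(C(=O)c1ccc(OC)cc1)c1cc(OC)cc(OC)c1
F5 | step 4 | (2S)-2-(3,5-dimethoxyphenyl)-2-[4-(1,3-dioxolan-2-yl)-2,6-bis(methoxymethoxy)phenyl]-1-(4-methoxyphenyl)ethan-1-ol | COCOc1cc(C2OCCO2)cc(OCOC)c1[C@@H](C(O)c1ccc(OC)cc1)c1cc(OC)cc(OC)c1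
F6 | step 5 | (E)-4-{2-[4-(tert-butyldimethylsilyloxy)phenyl]ethenyl}-3,5-dihydroxybenzaldehyde | O=Cc1cc(O)c(/C=C/c2ccc(O[Si](C)(C)C(C)(C)C)cc2)c(O)c1
F7 | step 5 | 5-iodo-1,3-phenylene diacetate | CC(=O)Oc1cc(I)cc(OC(C)=O)c1
F8 | step 5 | [3,5-bis(acetyloxy)phenyl](2,4,6-trimethylphenyl)iodonium trifluoromethanesulfonate | CC(=O)Oc1cc(cc(OC(C)=O)c1)[I+]c1c(C)cc(C)cc1C.[O-]S(=O)(=O)C(F)(F)F
F9 | step 5 | (2S,3S)-3-[3,5-bis(acetyloxy)phenyl]-2-[4-(tert-butyldimethylsilyloxy)phenyl]-4-hydroxy-2,3-dihydro-1-benzofuran-6-carbaldehyde | O=Cc1cc(O)c2c(c1)O[C@H](c1ccc(O[Si](C)(C)C(C)(C)C)cc1)[C@H]2c1cc(OC(C)=O)cc(OC(C)=O)c1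
F10 | step 3 | tributyl(3,5-dimethoxyphenyl)stannane | CCCC[Sn](CCCC)(CCCC)c1cc(OC)cc(OC)c1
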